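The quench of starting material by protic impurity has a half-life of 2.7 s with the impurity held at its charge, far shorter than the 80 s of Sunday's closed flask. You asked for a quick number and your hunch was Tuesday's dosing, so here is how I reckoned it.

in all of them: protic impurity 0.0400 M
- Thursday's: starting material 0.20 M; one stirred flow tank at steady state, fed with the mixture as stated, mean residence time 400 s
- Sunday's: starting material 0.20 M; a closed flask charged with all of it at once and left for 80 s; time 80 s
- Monday's: starting material 0.20 M; a single well-mixed tank run continuously and read at steady state, 80 s in it on average
- Tuesday's: starting material 0.20 M (fed, over 80.0 s); a stirred flask in which starting material is dosed at a steady rate over 80.0 s without added volume, worked up at 80 s; time 80 s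

    starting material + starting material ⇌ target (K1 = 12 /M, k1 = 0.14 /M/s)
    starting material + target → side product (k2 = 0.0074 /M/s)
    starting material + protic impurity → quenched substrate (k3 = 6.4 /M/s)

* the set-up with the highest amount of target at the outlet or at the end, in percent of the starting material put in ("none" if the first two lie within 2 percentage points) (Thursday's / Sunday's / Monday's / Tuesday's / none)
* amount of target at the outlet or at the end, in percent of the starting material put in, Thursday's
* amount of target at the outlet or at the end, in percent of the starting material put in, Sunday's
* amount of target at the outlet or at the end, in percent of the starting material put in, Monday's
* amount of target at the outlet or at the end, in percent of the starting material put in, Tuesday's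

- percent here means starting material units held: one target counts as two
- percent here means starting material units held: one side product counts as three
- two of one species on the left: rate k times its square, two consumed each time
- the stated concentrations are those of everything mixed, before any reaction; amounts are the same in each set-up
- the feed brings no volume worth counting
- run time (Sunday's): 80 s

Since the quench was so much faster, I treated it as finished and reckoned with the free charge, 0.160 M: the starting material left after each protic impurity, the limiting reagent of the quench, has taken one. That is 80.0% of the charge.

For Sunday's flask I put c(target) = K1·c(starting material)² and c(starting material) + 2·c(target) = free charge. This gave c(starting material) = 0.0634 M and c(target) = 0.0483 M, a ceiling of 48.3% of the charge.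

Sunday's flask relaxes towards that ceiling with a time constant of 21.2 s, shorter than the run. The half-life of target by step 2 alone, 7.8 min, is longer than the run. So I committed to Sunday's at somewhat under the ceiling. Tuesday's dose ends at 80.0 s, the moment of work-up, so I put Tuesday's flask lower, against your hunch.

The forecast named Sunday's, noting that “the quench is over in seconds”. It gave 38% for Thursday's, 45.7% for Sunday's, 37.2% for Monday's and 31.5% for Tuesday's.

The simulation gave Sunday's as best, with 38.0% for Thursday's, 45.7% for Sunday's, 37.2% for Monday's and 31.3% for Tuesday's. Sunday's flask had not come to rest at 80.0 s: by 800 s its target had fallen from 45.7% to 33.2% and its side product had risen from 2.55% to 20.5%. Starting material, target and side product together still held 80.0%, the free charge's 80.0%. The neighbour of Tuesday's flask with 0.068 M of protic impurity had a free charge of 66.0%, and at 80.0 s those same species held 66.0%, of which target was 21.5%.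

The numbers of this flask belong to no real substance.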